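In a one-step world E goes to L at the pseudo-first-order rate k[E], with k constant, and feeding becomes one integral.

all flasks: D 10 µM

|  | E | X | remark | time |
|---|---|---|---|---|
| Sunday's | 0.010 M | 0.013 M | run made earlier |  |
| Saturday's | 0.010 M | 0.0065 M | run made earlier |  |
| Tuesday's | 0.010 M | 0.026 M | run made earlier |  |
| green | 0.010 M (fed, over 12 d) | 0.0130 M | all else is in the flask from the start; the feed brings no volume worth counting | 20 d |
| ochre | 0.010 M | 0.0130 M | everything together at the start | 20 d |
| amber | 0.010 M | 0.0130 M (fed, over 12 d) | all else is in the flask from the start; the feed brings no volume worth counting | 20 d |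

| run | time / d | L / % |
|---|---|---|
| Sunday's | 3.00 | 22 |
| Sunday's | 6.00 | 33 |
| Sunday's | 10.0 | 45 |
| Sunday's | 12.0 | 51 |
| Sunday's | 15.0 | 54 |
| Sunday's | 20.0 | 58 |
| Saturday's | 1.67 | 8 |
| Saturday's | 2.50 | 13 |
| Saturday's | 4.00 | 17 |
| Saturday's | 8.00 | 27 |
| Saturday's | 12.0 | 32 |
| Saturday's | 20.0 | 37 |
| Tuesday's | 3.00 | 26 |
| Tuesday's | 6.00 | 42 |
| Tuesday's | 10.0 | 51 |
| Tuesday's | 12.0 | 52 |
| Tuesday's | 15.0 | 53 |
| Tuesday's | 20.0 | 49 |

(scatter of a reading: 1.5 percentage points)

* the flask with the highest amount of L, in percent of the E charged ("all alike" if they lie within 1.5 percentage points) (green / ochre / amber / all alike)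
* final L, as a percentage of the E charged, in green
* final L, as a percentage of the E charged, in ochre
* final L, as a percentage of the E charged, in amber

- the analysis behind the earlier runs scatters by 1.5 percentage points, standard deviation
- a reading or a percentage of L counts all its forms, free or not

*What is k?* Sunday's run has ochre's recipe, and its first reading, 22% at 3.00 d, gives k = 0.0828 /d.

*And green, where E enters evenly over τ = 12 d?* I integrate d[E]/dt = feed − k[E] up to τ, then plain decay up to T = 20 d. This gives the fed remainder, the share of charged E unreacted at T: g = (1 − e^(−kτ))/(kτ) · e^(−k(T−τ)) = 32.7%. Ochre's remainder in this world is e^(−kT) = 19.1%.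

*But that has 80.9% of E gone in Sunday's run, and L reads 58%. Isn't k broken?* The two figures differ, and I leave the difference unexplained. So I carry a ratio, assuming green turns the same share of reacted E into L as Sunday's run did. The ratio of E reacted, green to ochre, is 0.832. Times Sunday's reading, that gives my 48.3% for green, with ochre near the reading itself.

*Amber?* Saturday's first reading, with X halved, gives 0.0499 /d. That is 0.603 of k, above the 0.5 of plain proportion. So I place amber between green and ochre, without a number.

The forecast names ochre: green 36% (28% to 45%), ochre 58% (55% to 61%), amber 39% (31% to 48%). Its ground: “D appears to die with time”. For green it stands lower than my figure.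

    E + D ⇌ G (K = 18.1 /M, k = 8420 /M/h)
    Q ⇌ L, rate k2*(cs2 - [L]) while solid is left; crystals form when [L] > cs2 (solubility = 0.520 mM, k = 0.806 /h)
    X + L → Z (k = 1.12 /M/h)
    J → D + L (k = 9.96 /h)
    X + G → J (k = 3510 /M/h)

Green ends at 45.8%, ochre at 57.3%, amber at 53.8%, so ochre is highest. At 20.0 d green's catalyst stands as D 87.0%, G 5.15% and J 7.87%, together >99.9% of its charge. The fed remainder, 32.7%, stands beside green's E left, 33.8%.

For the neighbour of green with 2.5 × 10⁻⁵ M of D, taking k in proportion to [D], g becomes 7.04%. That flask computes to E 13% and L 68.8%, so g is lower there than the computed E.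

The runs are simulated with constants of no real substance, and the scatter is random.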